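## The problem

Target 10 is a flavonol. Benzene ring A is fused to the 4-pyranone ring C (O1, C2, C3, C4, C4a, C8a), and the catechol ring B stands on C2. The molecule is flat and has no stereocentre, so nothing has to be controlled in space. No C–C bond of the skeleton is hard to make, and the task is to tell the oxygen atoms apart. Ring A is a 1,2,3,5-tetraoxygenated benzene whose four oxygens all differ: O1 belongs to ring C, O8 is acetylated, O7 is methylated, O5 is a free chelated phenol, and only C6 bears hydrogen. The single acetate must sit on O8 while 3-OH, 5-OH, 3'-OH and 4'-OH stay free. Selective acetylation of the parent polyphenol is therefore ruled out, and the usual answer is an A-ring block with four different O-substituents and an orthogonal set of protecting groups. The C8–O bond is the expensive one, because 5,7-dioxygenated A rings are cheap but a further oxygen has to choose between C6 and C8. The aryl acetate does not survive hydroxide, alkoxide, amines or hot aqueous acid, and the free catechol and the 3-hydroxy-4-pyranone are oxidised by air in base, so every operation after the acetate appears must be neutral or acidic and free of nucleophiles. The feature that opens the problem is the position of C8: it lies between C7–OMe and C8a–O1 and para to C5–O, which makes it the best migrating carbon of the molecule towards an electron-poor oxygen. If the oxygen between C8 and the acetyl carbon is taken out, C8 and C4a both carry a C-acyl group on either side of C8a–O1, and C5 and C7 both carry oxygen, so ring A gains a mirror plane through C8a and C6 that the target hides.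

## Retrosynthesis

**10 ⇒ 9.** The bonds cut are the two O–CH2Ph bonds at O3' and O4' and the O5–CH3 bond. The last step must be free of base and nucleophile because of the acetate, which points to a boron Lewis acid with a cation trap. In 9 only the 5-methoxy group has a carbonyl neighbour (C4=O, peri), so chelation picks it out from the 7-methoxy group. Precursor 9 has one free hydroxy group where 10 has four. The forward reaction must cleave three ethers and spare O7–CH3 and the ester.

**9 ⇒ 7 (through 8).** The bond cut is C3–O. The neighbouring choice is to bring O3 in with the C ring by alkaline peroxide oxidation of a chalcone. That would expose an ortho-hydroxyaryl methyl ketone to Dakin conditions and would meet the tendency of 6'-alkoxychalcones to form aurones. A neutral dioxirane acting on the finished flavone avoids both problems and leaves the acetate alone. Precursor 7 is a plain flavone that an acyl-transfer synthesis can deliver. The forward reaction must oxidise only C2=C3.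

**7 ⇒ 6 (key disconnection).** The C8–O bond is cut and C8 is joined directly to the acetyl carbon, which is a retro-Baeyer–Villiger step. The neighbouring cut, O8–C(acyl), leads back to a free 8-OH, hence to a third kind of protecting group and to an A ring with four different oxygens. Compound 6 is no smaller than 7, but it is simpler where it counts. Its ring A carries two pairs of like substituents (two C-acyl carbons, two methoxy groups), and it falls back on a C2v-symmetric benzene. The C-acetyl group is also a base-stable carrier of the future acetate through the enolate chemistry that builds ring C. The forward reaction must give aryl and not methyl migration and must not attack C4=O, C2=C3 or the benzyl ethers. It also makes the two methoxy groups different, which the step 10 ⇒ 9 relies on.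

**6 ⇒ 4 (through 5).** The bonds cut are O1–C2 and C2–C3. An intermolecular condensation on one of two equal acetyl groups would be statistical. An aroyl group parked on the oxygen between them can be handed over only once and to either neighbour with the same result, so the symmetry is broken cleanly. Precursor 4 is a simple aryl ester. The forward reaction is an O→C acyl shift followed by cyclodehydration, and it must leave the second acetyl group untouched.

**4 ⇒ 2 + 3.** The bond cut is the ester C–O bond. This is the only convergent union of the route, and it joins all carbons of rings A and C with ring B. Both partners are small, and 3 is an article of commerce. The forward reaction must acylate a hindered but acidic phenol, which is the only hydroxy group of 2.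

**2 ⇒ 1.** The bonds cut are the two O–CH3 bonds. Compound 1 is a commercial, C2v-symmetric triphenol. Methyl is chosen for both outer oxygens because one of them stays in the target and the other becomes removable by chelation after the key step. The forward reaction must cap the two outer hydroxy groups and leave the central, doubly flanked one free.

## Roads not taken

**Alternative 1:** This is the most obvious route. The cut is the O8–C(acyl) bond, and ring C is then opened to a chalcone. In the forward direction, acetophenone A1 undergoes Claisen–Schmidt condensation to chalcone A2. Algar–Flynn–Oyamada oxidation, 3-O-benzylation and removal of the acetal give phenol A3, which is acetylated and hydrogenolysed. A1 carries four different oxygen substituents on one benzene ring and needs a long preparation that itself includes the difficult C–O bond at the future C8. 2'-Hydroxy-6'-alkoxychalcones such as A2 are the substrates that turn towards aurones in the key oxidation. Three kinds of protecting group are needed, against two in the chosen plan, and the step count is about twice as high.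

**Alternative 2:** The cut is C8–O on the intact flavonol, that is, a C8–H oxidation. In the forward direction, the tribenzyl ether A4 is oxidised para to its 5-phenolate (Elbs persulfate oxidation) to quinol A5, whose non-chelated 8-OH is acetylated before hydrogenolysis. A bolder variant oxidises the 5-phenol of A4 with hypervalent iodine or at an anode in acetate medium to place the acetate directly. A4 is itself the product of a multi-step differentiation of five hydroxy groups. The persulfate reaction typically stops at low conversion and needs hot acid to free the phenol. The phenoxenium variant is electronically mismatched: O7 and O1 stand on C7 and C8a, which are meta to C5–O and carry none of the positive charge, C4a bears an acyl group, and ring B with C2=C3 is the more oxidisable part. In the chosen key step the same three oxygens stand ortho, ortho and para to the migrating carbon and all help.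

**Alternative 3:** The cuts are C4a–C4 and C8a–O1, leading back to a quinone. In the forward direction, quinone A6 takes up an acyl radical from an aldehyde (photo-Friedel–Crafts acylation, a union of two electrophilic carbons) to give acylhydroquinone A7. This is elaborated to the flavone-5,8-quinone A8, which is reduced and acetylated at the non-chelated 8-OH. The only free ortho-hydroxy group of A7 closes ring C towards the 5,6,7-pattern. The 5,7,8-pattern requires re-oxidation to the acylquinone and an addition–elimination at the methoxy-bearing carbon. The route therefore passes through several redox adjustments and an air-sensitive 5,8-quinol, and the acetate still costs a step of its own.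

Key step: step 4

Remark on the chemistry: the target has no stereocentre and no hindered axis, and its SMILES holds no stereodescriptor. It is achiral, so the request for a single enantiomer asks for nothing further. Compounds 1 and 3 are taken as catalogue compounds.

## Route

Step 1
Reactants: 1 2,4-diacetylphloroglucinol
Product: 2 2,6-diacetyl-3,5-dimethoxyphenol
Conditions: Me2SO4 (2.05 equiv), K2CO3, acetone, reflux
Reagents that add atoms: dimethyl sulfate, COS(=O)(=O)OC
Why: Williamson O-methylation under chelation control, the reaction type that turns phloroacetophenone into its 4,6-dimethyl ether; each outer hydroxy group is para to one acetyl group and open on one side, whereas the central one is flanked by both acetyl groups and stays hydrogen-bonded to either carbonyl, so it should be alkylated last. The mirror symmetry of 1 is kept.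

Step 2
Reactants: 2 2,6-diacetyl-3,5-dimethoxyphenol; 3 3,4-bis(benzyloxy)benzoic acid
Product: 4 2,6-diacetyl-3,5-dimethoxyphenyl 3,4-bis(benzyloxy)benzoate
Conditions: DCC, DMAP (cat.), CH2Cl2, 0 °C → rt
Reagents that add atoms: none
Why: Steglich esterification; the acidic phenol of 2 is acylated by the acylpyridinium ion formed from 3. It is the only hydroxy group present, so exactly one aroyl group is loaded between the two equivalent acetyl groups.

Step 3
Reactants: 4 2,6-diacetyl-3,5-dimethoxyphenyl 3,4-bis(benzyloxy)benzoate
Product: 6 8-acetyl-2-[3,4-bis(benzyloxy)phenyl]-5,7-dimethoxy-4H-chromen-4-one, via Baker–Venkataraman diketone 5 (not isolated)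
Conditions: LiHMDS (3.2 equiv), THF, −78 → 0 °C; AcOH quench, solvent switch; p-TsOH·H2O (cat.), toluene, 90 °C
Reagents that add atoms: none
Why: Baker–Venkataraman O→C acyl shift and acid cyclodehydration, the standard flavone synthesis; the enolate of either acetyl group (mirror-related, so both give the same product) attacks the neighbouring ester through a six-membered transition state to give 5, whose freed phenol adds to the aroyl carbonyl (6-exo-trig) and loses water. The aroyl group is delivered intramolecularly and only once, so the second acetyl group stays untouched and becomes the C8 acetyl group.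

Step 4
Reactants: 6 8-acetyl-2-[3,4-bis(benzyloxy)phenyl]-5,7-dimethoxy-4H-chromen-4-one
Product: 7 2-[3,4-bis(benzyloxy)phenyl]-5,7-dimethoxy-4-oxo-4H-chromen-8-yl acetate
Conditions: mCPBA (3 equiv), TFA (0.5 equiv), CH2Cl2, 0 °C → rt, dark
Reagents that add atoms: 3-chloroperoxybenzoic acid, OOC(=O)c1cccc(Cl)c1
Why: Baeyer–Villiger oxidation of an aryl methyl ketone, closest in type to the oxidation of 2,6- and 2,4,6-alkoxyacetophenones to aryl acetates. The C8 acetyl group is turned out of the plane of ring A by O1 and the 7-methoxy group, so its carbonyl is unconjugated and should add the peracid like a dialkyl ketone to give the Criegee adduct. In the adduct C8 migrates to the proximal peroxide oxygen antiperiplanar to the O–O bond while 3-chlorobenzoate leaves, and the positive charge that builds up in ring A is taken up by O7 and O1 (ortho) and O5 (para), so aryl migration should outrun methyl migration by a wide margin. The acetate thus forms directly on O8 without a free 8-OH ever existing, so the C8–O bond and the placing of the one acyl group are settled together. No ring is closed and no stereocentre is formed. The chemoselectivity rests on the substrate: C4=O is a vinylogous ester within a 4-pyranone and does not add peracid, C2=C3 is electron-poor and still carries no oxygen at C3 (the reason why step 5 comes afterwards), and benzyl ethers and alkoxyarenes are inert to mCPBA. The step also ends the near-equivalence of the two methoxy groups, because afterwards only the 5-methoxy group has a carbonyl neighbour.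

Step 5
Reactants: 7 2-[3,4-bis(benzyloxy)phenyl]-5,7-dimethoxy-4-oxo-4H-chromen-8-yl acetate
Product: 9 2-[3,4-bis(benzyloxy)phenyl]-3-hydroxy-5,7-dimethoxy-4-oxo-4H-chromen-8-yl acetate, via flavone 2,3-epoxide 8 (not isolated)
Conditions: DMDO (acetone solution, 4 equiv), CH2Cl2, 0 °C → rt; then p-TsOH·H2O (cat.)
Reagents that add atoms: dimethyldioxirane, CC1(C)OO1
Why: Epoxidation of the flavone C2=C3 bond by a neutral dioxirane and acid-catalysed isomerisation of the epoxide, a known flavone-to-flavonol conversion that tolerates benzyl ethers; O1 and the electron-rich aryl group open the epoxide at C2 and loss of H3 gives the enol. The two stereocentres of racemic 8 vanish in the same flask, and the medium holds neither base nor nucleophile, so the acetate is safe.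

Step 6
Reactants: 9 2-[3,4-bis(benzyloxy)phenyl]-3-hydroxy-5,7-dimethoxy-4-oxo-4H-chromen-8-yl acetate
Product: 10 gossypetin 7-methyl ether 8-acetate [2-(3,4-dihydroxyphenyl)-3,5-dihydroxy-7-methoxy-4-oxo-4H-chromen-8-yl acetate]
Conditions: BCl3 (8 equiv), pentamethylbenzene (6 equiv), CH2Cl2, −78 → 0 °C; cold aqueous pH 4 buffer
Reagents that add atoms: none
Why: Lewis-acid ether cleavage; aryl benzyl ethers are cleaved by BCl3 with pentamethylbenzene as a non-basic trap for the benzyl cation, and the 5-methoxy group is cleaved by chelation of boron between O4 and O5 followed by attack of chloride on the methyl group. The 7-methoxy group has had no carbonyl neighbour since step 4, the aryl acetate is not attacked by BCl3 in the cold, and no Fries shift is possible because C7, C8a and C5 are all substituted.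

## Compound list

1 | 2,4-diacetylphloroglucinol [1,1'-(2,4,6-trihydroxybenzene-1,3-diyl)diethanone] | CC(=O)c1c(O)cc(O)c(C(C)=O)c1O | starting material
2 | 2,6-diacetyl-3,5-dimethoxyphenol | CC(=O)c1c(OC)cc(OC)c(C(C)=O)c1O | intermediate
3 | 3,4-bis(benzyloxy)benzoic acid | OC(=O)c1ccc(OCc2ccccc2)c(OCc2ccccc2)c1 | starting material
4 | 2,6-diacetyl-3,5-dimethoxyphenyl 3,4-bis(benzyloxy)benzoate | CC(=O)c1c(OC)cc(OC)c(C(C)=O)c1OC(=O)c1ccc(OCc2ccccc2)c(OCc2ccccc2)c1 | intermediate
5 | 1-(3-acetyl-2-hydroxy-4,6-dimethoxyphenyl)-3-[3,4-bis(benzyloxy)phenyl]propane-1,3-dione | CC(=O)c1c(OC)cc(OC)c(C(=O)CC(=O)c2ccc(OCc3ccccc3)c(OCc3ccccc3)c2)c1O | intermediate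
6 | 8-acetyl-2-[3,4-bis(benzyloxy)phenyl]-5,7-dimethoxy-4H-chromen-4-one | COc1cc(OC)c2c(=O)cc(-c3ccc(OCc4ccccc4)c(OCc4ccccc4)c3)oc2c1C(C)=O | intermediate
7 | 2-[3,4-bis(benzyloxy)phenyl]-5,7-dimethoxy-4-oxo-4H-chromen-8-yl acetate | COc1cc(OC)c2c(=O)cc(-c3ccc(OCc4ccccc4)c(OCc4ccccc4)c3)oc2c1OC(C)=O | intermediate
8 | 2,3-epoxide of 7 (racemic, cis-fused by necessity; both centres are lost in the same flask) | COc1cc(OC)c2C(=O)C3OC3(c4ccc(OCc5ccccc5)c(OCc5ccccc5)c4)Oc2c1OC(C)=O | intermediate
9 | 2-[3,4-bis(benzyloxy)phenyl]-3-hydroxy-5,7-dimethoxy-4-oxo-4H-chromen-8-yl acetate | COc1cc(OC)c2c(=O)c(O)c(-c3ccc(OCc4ccccc4)c(OCc4ccccc4)c3)oc2c1OC(C)=O | intermediate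
10 | gossypetin 7-methyl ether 8-acetate | COc1cc(O)c2c(=O)c(O)c(-c3ccc(O)c(O)c3)oc2c1OC(C)=O | target

## Step count and risks

The route has 6 steps in total. The longest linear sequence is also 6 steps (1 → 2 → 4 → 6 → 7 → 9 → 10).

**Step 4 (key step).** The most likely failure is slow addition of the peracid to the carbonyl, which is flanked on both sides, so that the reaction stalls. Hydrogen bonding or protonation of the basic pyranone carbonyl by the acid co-catalyst would also lower the donor power of ring A and slow the migration, and long reaction times invite electrophilic hydroxylation at C6. The fallback sets out from 2 and returns at 7. It moves the carbon-to-oxygen shift to the start, where a free ortho-phenolate drives it. Dakin oxidation of 2 (1 equiv H2O2, aqueous NaOH, 0 °C) should convert one of the two equivalent acetyl groups and give 1-(2,3-dihydroxy-4,6-dimethoxyphenyl)ethanone F1. Double Steglich esterification with 3 gives 3-acetyl-4,6-dimethoxy-1,2-phenylene bis[3,4-bis(benzyloxy)benzoate] F2. The conditions of step 3 shift the aroyl group next to the acetyl group and close ring C to give 2-[3,4-bis(benzyloxy)phenyl]-5,7-dimethoxy-4-oxo-4H-chromen-8-yl 3,4-bis(benzyloxy)benzoate F3. Methanolysis (K2CO3, MeOH) frees 2-[3,4-bis(benzyloxy)phenyl]-8-hydroxy-5,7-dimethoxy-4H-chromen-4-one F4, whose only hydroxy group is acetylated (Ac2O, pyridine) to 7. The direct delivery of the acetate is given up and the route grows longer, but the symmetric starting point is kept.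

**Step 1.** Regiocontrol may be incomplete. Methylation of the central hydroxy group may compete with that of the second outer one, and some over-methylation may occur, because all three phenols are activated by two acyl groups. The fallback sets out from 1 and returns at 2. Exhaustive methylation (excess Me2SO4, K2CO3, DMF) gives 1,1'-(2,4,6-trimethoxybenzene-1,3-diyl)diethanone F5. One equivalent of BCl3 (CH2Cl2, −78 → 0 °C) should then remove the central methyl group. That methoxy group is twisted out of plane by two ortho substituents, is the most Lewis basic, and can be chelated from either carbonyl.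

**Step 3.** The hindered ester has a good leaving group, so base may cleave it before the acyl shift. The free acetyl enolate may also condense intermolecularly, and the C8 acetyl group may be lost by protodeacylation in the acid phase. The fallback sets out from 2 and returns at 6. Claisen–Schmidt condensation of 2 with one equivalent of commercial 3,4-bis(benzyloxy)benzaldehyde F6 (KOH, EtOH) gives (E)-1-(3-acetyl-2-hydroxy-4,6-dimethoxyphenyl)-3-[3,4-bis(benzyloxy)phenyl]prop-2-en-1-one F7, which is cyclised oxidatively (I2 cat., DMSO, 120 °C) to 6. The price is statistical formation of some bis-condensation product.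

**Step 5.** Epoxidation of the vinylogous ester may be sluggish, so that oxidation of the benzylic C–H bonds or further oxidation of the flavonol formed begins to compete. The fallback sets out from 6 and returns at 10. It installs O3 by anion chemistry before the acetate exists. LDA (2.5 equiv, THF, −78 °C) first protects the acetyl group as its enolate and then lithiates C3. B(OMe)3 followed by H2O2/AcOH gives 8-acetyl-2-[3,4-bis(benzyloxy)phenyl]-3-hydroxy-5,7-dimethoxy-4H-chromen-4-one F8. Benzylation (BnBr, K2CO3, DMF) gives 8-acetyl-3-(benzyloxy)-2-[3,4-bis(benzyloxy)phenyl]-5,7-dimethoxy-4H-chromen-4-one F9. The conditions of step 4 give 3-(benzyloxy)-2-[3,4-bis(benzyloxy)phenyl]-5,7-dimethoxy-4-oxo-4H-chromen-8-yl acetate F10, and the conditions of step 6 give 10.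

**Step 6.** The 5-O-demethylation may be incomplete because boron is tied up in the five-membered chelate between O3 and O4. Stray benzyl cations may C-benzylate the electron-rich rings, and the acetate may be lost during hydrolysis of the borates. The fallback sets out from 9 and returns at 10. It separates the two tasks. Neutral hydrogenolysis (H2, Pd/C, EtOAc/THF) gives 2-(3,4-dihydroxyphenyl)-3-hydroxy-5,7-dimethoxy-4-oxo-4H-chromen-8-yl acetate F11 without any cation being formed. Aluminium chloride in acetonitrile can bind O3, O4 and O5 at one six-coordinate centre and should then cleave only the 5-methoxy group to give 10.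

## Further compounds

F1 | step 4 | 1-(2,3-dihydroxy-4,6-dimethoxyphenyl)ethanone | CC(=O)c1c(OC)cc(OC)c(O)c1O
F2 | step 4 | 3-acetyl-4,6-dimethoxy-1,2-phenylene bis[3,4-bis(benzyloxy)benzoate] | CC(=O)c1c(OC)cc(OC)c(OC(=O)c2ccc(OCc3ccccc3)c(OCc3ccccc3)c2)c1OC(=O)c1ccc(OCc2ccccc2)c(OCc2ccccc2)c1
F3 | step 4 | 2-[3,4-bis(benzyloxy)phenyl]-5,7-dimethoxy-4-oxo-4H-chromen-8-yl 3,4-bis(benzyloxy)benzoate | COc1cc(OC)c2c(=O)cc(-c3ccc(OCc4ccccc4)c(OCc4ccccc4)c3)oc2c1OC(=O)c1ccc(OCc2ccccc2)c(OCc2ccccc2)c1
F4 | step 4 | 2-[3,4-bis(benzyloxy)phenyl]-8-hydroxy-5,7-dimethoxy-4H-chromen-4-one | COc1cc(OC)c2c(=O)cc(-c3ccc(OCc4ccccc4)c(OCc4ccccc4)c3)oc2c1O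
F5 | step 1 | 1,1'-(2,4,6-trimethoxybenzene-1,3-diyl)diethanone | CC(=O)c1c(OC)cc(OC)c(C(C)=O)c1OC
F6 | step 3 | 3,4-bis(benzyloxy)benzaldehyde (purchased) | O=Cc1ccc(OCc2ccccc2)c(OCc2ccccc2)c1
F7 | step 3 | (E)-1-(3-acetyl-2-hydroxy-4,6-dimethoxyphenyl)-3-[3,4-bis(benzyloxy)phenyl]prop-2-en-1-one | CC(=O)c1c(OC)cc(OC)c(C(=O)/C=C/c2ccc(OCc3ccccc3)c(OCc3ccccc3)c2)c1O
F8 | step 5 | 8-acetyl-2-[3,4-bis(benzyloxy)phenyl]-3-hydroxy-5,7-dimethoxy-4H-chromen-4-one | COc1cc(OC)c2c(=O)c(O)c(-c3ccc(OCc4ccccc4)c(OCc4ccccc4)c3)oc2c1C(C)=O
F9 | step 5 | 8-acetyl-3-(benzyloxy)-2-[3,4-bis(benzyloxy)phenyl]-5,7-dimethoxy-4H-chromen-4-one | COc1cc(OC)c2c(=O)c(OCc3ccccc3)c(-c3ccc(OCc4ccccc4)c(OCc4ccccc4)c3)oc2c1C(C)=O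
F10 | step 5 | 3-(benzyloxy)-2-[3,4-bis(benzyloxy)phenyl]-5,7-dimethoxy-4-oxo-4H-chromen-8-yl acetate | COc1cc(OC)c2c(=O)c(OCc3ccccc3)c(-c3ccc(OCc4ccccc4)c(OCc4ccccc4)c3)oc2c1OC(C)=O
F11 | step 6 | 2-(3,4-dihydroxyphenyl)-3-hydroxy-5,7-dimethoxy-4-oxo-4H-chromen-8-yl acetate | COc1cc(OC)c2c(=O)c(O)c(-c3ccc(O)c(O)c3)oc2c1OC(C)=O
A1 | alternative 1 | 1-[6-(benzyloxy)-2-hydroxy-4-methoxy-3-(methoxymethoxy)phenyl]ethanone | CC(=O)c1c(O)c(OCOC)c(OC)cc1OCc1ccccc1
A2 | alternative 1 | (E)-1-[6-(benzyloxy)-2-hydroxy-4-methoxy-3-(methoxymethoxy)phenyl]-3-[3,4-bis(benzyloxy)phenyl]prop-2-en-1-one | O=C(/C=C/c1ccc(OCc2ccccc2)c(OCc2ccccc2)c1)c1c(O)c(OCOC)c(OC)cc1OCc1ccccc1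
A3 | alternative 1 | 3,5-bis(benzyloxy)-2-[3,4-bis(benzyloxy)phenyl]-8-hydroxy-7-methoxy-4H-chromen-4-one | COc1cc(OCc2ccccc2)c2c(=O)c(OCc3ccccc3)c(-c3ccc(OCc4ccccc4)c(OCc4ccccc4)c3)oc2c1O
A4 | alternative 2 | 3-(benzyloxy)-2-[3,4-bis(benzyloxy)phenyl]-5-hydroxy-7-methoxy-4H-chromen-4-one | COc1cc(O)c2c(=O)c(OCc3ccccc3)c(-c3ccc(OCc4ccccc4)c(OCc4ccccc4)c3)oc2c1
A5 | alternative 2 | 3-(benzyloxy)-2-[3,4-bis(benzyloxy)phenyl]-5,8-dihydroxy-7-methoxy-4H-chromen-4-one | COc1cc(O)c2c(=O)c(OCc3ccccc3)c(-c3ccc(OCc4ccccc4)c(OCc4ccccc4)c3)oc2c1O
A6 | alternative 3 | 2,6-dimethoxy-1,4-benzoquinone | COC1=CC(=O)C=C(OC)C1=O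
A7 | alternative 3 | 1-(3,6-dihydroxy-2,4-dimethoxyphenyl)ethanone | CC(=O)c1c(O)cc(OC)c(O)c1OC
A8 | alternative 3 | 3-(benzyloxy)-2-[3,4-bis(benzyloxy)phenyl]-7-methoxy-4H-chromene-4,5,8-trione | COC1=CC(=O)C2=C(OC(c3ccc(OCc4ccccc4)c(OCc4ccccc4)c3)=C(OCc3ccccc3)C2=O)C1=O
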